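## Retrosynthetic overview
1. Last bond: the C(sp3)–C(sp2) bond between the ring A side-chain methine and the trisubstituted alkene. It comes from a racemic 1-(pyronyl)ethyl chloride and an unprotected (E)-alkenyl bromide triol by an enantioconvergent nickel radical cross-coupling, which sets the isolated (S) centre.
2. The bromide triol comes from a vinylogous aldol between the free ethyl group of ring B and a 2,3-anti β-silyloxy aldehyde. The aldehyde comes from (E)-3-bromo-2-methylacrolein by anti-crotylboration and oxidative cleavage.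
3. The hydroxypentyl arm of ring B comes from the same racemic chloride and propionyl chloride by a nickel radical acyl coupling, followed by a Felkin–Anh reduction.
4. Ring order: rings A and B are the same 2,6-diethyl-3,5-dimethyl-4-pyrone, formed once in step 1 from pentan-3-one and propionic acid. No ring is formed later.

Assumption: the sense of induction of both nickel/bis(oxazoline) catalysts is taken from 1-arylethyl chlorides, with the pyrone in place of the aryl group. If a model run shows the opposite sense, the mirror-image ligand is used.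

## Route

Step 1
Reactants: 1 pentan-3-one; 2 propionic acid (2.5 equiv)
Product: 4 2,6-diethyl-3,5-dimethyl-4H-pyran-4-one, via 4,6-dimethylnonane-3,5,7-trione 3 (not isolated)
Conditions: polyphosphoric acid, 130 °C, 3 h; then ice–water
Reagents that add atoms: none
Why: Polyphosphoric-acid-mediated double C-acylation of the ketone at both α-carbons gives the 1,3,5-triketone, which cyclodehydrates in the same medium (classical 4-pyrone synthesis); no stereocentre is formed.

Step 2
Reactants: 4 2,6-diethyl-3,5-dimethyl-4H-pyran-4-one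
Product: 6 (±)-2-(1-chloroethyl)-6-ethyl-3,5-dimethyl-4H-pyran-4-one, via lithium (Z)-6-ethyl-2-ethylidene-3,5-dimethyl-2H-pyran-4-olate 5 (not isolated)
Conditions: LiN(SiMe3)2 (1.05 equiv), THF, −78 °C; cannulated into C2Cl6 (1.2 equiv), THF, −78 °C
Reagents that add atoms: hexachloroethane, ClC(Cl)(Cl)C(Cl)(Cl)Cl
Why: Vinylogous enolate formation (γ-deprotonation of the 2-ethyl CH2) is followed by electrophilic chlorination at the exocyclic carbon; inverse addition limits proton exchange and dichlorination, and the racemate is wanted because both later couplings are stereoconvergent.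

Step 3
Reactants: 6 (±)-2-(1-chloroethyl)-6-ethyl-3,5-dimethyl-4H-pyran-4-one; 7 propionyl chloride
Product: 8 2-ethyl-3,5-dimethyl-6-[(2S)-3-oxopentan-2-yl]-4H-pyran-4-one
Conditions: NiCl2(dme) (10 mol %), (S,S)-Ph-BOX [2,2'-(propane-2,2-diyl)bis((4S)-4-phenyl-4,5-dihydrooxazole), 22 mol %], Mn powder (3 equiv), 2,6-dimethylbenzoic acid (0.75 equiv), 3 Å MS, DMA–THF 3:7, 20 °C; short Florisil pad, used the same day
Reagents that add atoms: none
Why: Proposed new method: the enantioconvergent nickel-catalysed reductive acyl cross-coupling known for racemic 1-arylethyl chlorides and acid chlorides is extended to the 1-(4-pyron-2-yl)ethyl chloride; zerovalent nickel inserts into the acyl chloride, monovalent nickel abstracts Cl from either enantiomer of 6 to give the planar pyrone-stabilised secondary radical, the chiral acyl complex of divalent nickel captures it, and reductive elimination from trivalent nickel sets the (S) methine under ligand control, while the base-free medium and the A(1,3) strain from the ring methyl slow enolisation of the product.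

Step 4
Reactants: 8 2-ethyl-3,5-dimethyl-6-[(2S)-3-oxopentan-2-yl]-4H-pyran-4-one
Product: 9 2-ethyl-6-[(2R,3R)-3-hydroxypentan-2-yl]-3,5-dimethyl-4H-pyran-4-one
Conditions: LiBH(s-Bu)3 (L-Selectride, 1.1 equiv), THF, −78 °C; pH 7 buffer, 30% H2O2, 0 °C
Reagents that add atoms: none
Why: This is a Felkin–Anh controlled hydride reduction; the pyrone is the large group perpendicular to the C=O, its ring oxygen is too poor a donor to chelate, and the bulky hydride attacks anti to it, giving the 2,3-anti (2R,3R) alcohol, while the fully substituted vinylogous-ester pyrone carbonyl is inert at −78 °C.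

Step 5
Reactants: 10 methacrolein
Product: 12 (E)-3-bromo-2-methylprop-2-enal, via 2,3-dibromo-2-methylpropanal 11 (not isolated)
Conditions: Br2 (1.0 equiv), CH2Cl2, −78 to 0 °C; then Et3N (1.2 equiv), 0 °C to rt
Reagents that add atoms: bromine, BrBr
Why: Bromination–dehydrobromination; E2 loss of the tertiary bromide with the bromine-acidified C3–H gives the conjugated bromoenal as the more stable E isomer (Br trans to CHO), which fixes the alkene geometry of the target.

Step 6
Reactants: 13 trans-but-2-ene; 12 (E)-3-bromo-2-methylprop-2-enal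
Product: 18 (1E,3S,4S)-1-bromo-2,4-dimethylhexa-1,5-dien-3-ol, via (E)-crotylpotassium 14 (not isolated), via potassium (E)-crotyl(methoxy)diisopinocampheylborate 15 (not isolated), via (E)-crotyldiisopinocampheylborane 16 (not isolated), via homoallylic diisopinocampheylborinate 17 (not isolated)
Conditions: 13, n-BuLi, KOt-Bu, THF, −78 to −45 °C; (−)-Ipc2BOMe [from (+)-α-pinene], −78 °C; BF3·OEt2; 12, −78 °C; NaOH, H2O2
Reagents that add atoms: none
Why: Brown asymmetric crotylboration through a closed chair transition state; the E-crotyl geometry gives the anti methyl/hydroxyl pair and the isopinocampheyl groups derived from (+)-α-pinene select the aldehyde face that gives (3S,4S).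

Step 7
Reactants: 18 (1E,3S,4S)-1-bromo-2,4-dimethylhexa-1,5-dien-3-ol
Product: 19 [(1E,3S,4S)-1-bromo-2,4-dimethylhexa-1,5-dien-3-yl]oxy(triethyl)silane
Conditions: TESCl (1.2 equiv), imidazole (2 equiv), CH2Cl2, 0 °C to rt
Reagents that add atoms: chlorotriethylsilane (TESCl), CC[Si](Cl)(CC)CC
Why: Standard silyl ether protection; a non-chelating β-silyloxy group is needed for Felkin and 1,3-anti control in step 9, and it falls off in a mild acid quench.

Step 8
Reactants: 19 [(1E,3S,4S)-1-bromo-2,4-dimethylhexa-1,5-dien-3-yl]oxy(triethyl)silane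
Product: 21 (2R,3S,4E)-5-bromo-2,4-dimethyl-3-(triethylsilyloxy)pent-4-enal, via vicinal diol 20 (not isolated)
Conditions: OsO4 (2 mol %), NaIO4 (4 equiv), 2,6-lutidine (2 equiv), dioxane–H2O 3:1, rt
Reagents that add atoms: osmium tetroxide (oxygen carrier), O=[Os](=O)(=O)=O; sodium periodate (terminal oxidant), [Na+].[O-]I(=O)(=O)=O
Why: Lemieux–Johnson oxidative cleavage; the electron-poor, hindered bromoalkene is much less reactive toward OsO4 than the monosubstituted vinyl group, and the lutidine buffer prevents epimerisation of the α-methyl aldehyde.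

Step 9
Reactants: 9 2-ethyl-6-[(2R,3R)-3-hydroxypentan-2-yl]-3,5-dimethyl-4H-pyran-4-one (1.2 equiv); 21 (2R,3S,4E)-5-bromo-2,4-dimethyl-3-(triethylsilyloxy)pent-4-enal
Product: 24 2-[(2S,3S,4S,5S,6E)-7-bromo-3,5-dihydroxy-4,6-dimethylhept-6-en-2-yl]-6-[(2R,3R)-3-hydroxypentan-2-yl]-3,5-dimethyl-4H-pyran-4-one, via dilithium alkoxide-dienolate 22 (not isolated), via triethylsilyl-protected aldol adduct 23 (not isolated)
Conditions: 9, LiN(SiMe3)2 (2.5 equiv), THF, −78 °C, 45 min; 21, −78 °C, 1 h; then 1 M aq HCl, THF, 0 °C to rt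
Reagents that add atoms: none
Why: Vinylogous aldol addition of a lithiated 2-ethyl-4-pyrone, with the carbinol masked in situ as its lithium alkoxide; A(1,3) strain places the ethylidene methyl away from the ring methyl, the remote O–Li forces an open transition state that is expected to give the anti methine/carbinol pair as with E-configured extended dienolates, the aldehyde face is fixed by reinforcing Felkin–Anh and 1,3-anti (polar) induction in the 2,3-anti aldehyde, the acid quench removes the TES group in the same flask, and minor isomers are removed by chromatography.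

Step 10
Reactants: 24 bromide triol of step 9; 6 (±)-2-(1-chloroethyl)-6-ethyl-3,5-dimethyl-4H-pyran-4-one (1.5 equiv)
Product: 25 2-ethyl-6-[(2S,3E,5S,6S,7S,8S)-5,7-dihydroxy-8-{6-[(2R,3R)-3-hydroxypentan-2-yl]-3,5-dimethyl-4-oxo-4H-pyran-2-yl}-4,6-dimethylnon-3-en-2-yl]-3,5-dimethyl-4H-pyran-4-one (target)
Conditions: NiCl2(dme) (10 mol %), (3aR,3a'R,8aS,8a'S)-2,2'-(cyclopropane-1,1-diyl)bis(3a,8a-dihydro-8H-indeno[1,2-d]oxazole) (11 mol %), Mn powder (3 equiv), NaI (0.5 equiv), DMA, 0 °C
Reagents that add atoms: none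
Why: Proposed new method: the nickel-catalysed enantioconvergent reductive cross-electrophile alkenylation known for racemic 1-arylethyl chlorides and (E)-alkenyl bromides is extended to the pyronylethyl chloride and to an unprotected β,β-disubstituted alkenyl bromide; zerovalent nickel inserts into C–Br with retention of the E geometry, monovalent nickel abstracts Cl from either enantiomer of 6 to give the planar pyrone-delocalised secondary radical, the chiral alkenyl complex of divalent nickel captures it, and reductive elimination from trivalent nickel forms the C2–C3 bond of the nonenyl chain, so the ligand alone sets the isolated (S) centre, Mn closes the cycle, and the base-free medium leaves the three hydroxyl groups and all resident stereocentres untouched.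

## Compound list
1 | pentan-3-one | CCC(=O)CC | starting material
2 | propionic acid | CCC(=O)O | starting material
3 | 4,6-dimethylnonane-3,5,7-trione | CCC(=O)C(C)C(=O)C(C)C(=O)CC | intermediate
4 | 2,6-diethyl-3,5-dimethyl-4H-pyran-4-one | CCc1oc(CC)c(C)c(=O)c1C | intermediate
5 | lithium (Z)-6-ethyl-2-ethylidene-3,5-dimethyl-2H-pyran-4-olate | [Li+].CC1=C([O-])C(C)=C(CC)O/C1=C\C | intermediate
6 | (±)-2-(1-chloroethyl)-6-ethyl-3,5-dimethyl-4H-pyran-4-one (racemic) | CCc1oc(C(C)Cl)c(C)c(=O)c1C | intermediate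
7 | propionyl chloride | CCC(=O)Cl | starting material
8 | 2-ethyl-3,5-dimethyl-6-[(2S)-3-oxopentan-2-yl]-4H-pyran-4-one | CCc1oc([C@H](C)C(=O)CC)c(C)c(=O)c1C | intermediate
9 | 2-ethyl-6-[(2R,3R)-3-hydroxypentan-2-yl]-3,5-dimethyl-4H-pyran-4-one | CCc1oc([C@H](C)[C@H](O)CC)c(C)c(=O)c1C | intermediate
10 | methacrolein | CC(=C)C=O | starting material
11 | 2,3-dibromo-2-methylpropanal (racemic) | CC(Br)(CBr)C=O | intermediate
12 | (E)-3-bromo-2-methylprop-2-enal | Br/C=C(\C)C=O | intermediate
13 | trans-but-2-ene | C/C=C/C | starting material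
14 | (E)-crotylpotassium | [K+].C/C=C/[CH2-] | intermediate
15 | potassium (E)-crotyl(methoxy)diisopinocampheylborate | [K+].C/C=C/C[B-](OC)([C@@H]1C[C@@H]2C[C@H]([C@H]1C)C2(C)C)[C@@H]1C[C@@H]2C[C@H]([C@H]1C)C2(C)C | intermediate
16 | (E)-crotyldiisopinocampheylborane, Ipc from (+)-α-pinene | C/C=C/CB([C@@H]1C[C@@H]2C[C@H]([C@H]1C)C2(C)C)[C@@H]1C[C@@H]2C[C@H]([C@H]1C)C2(C)C | intermediate
17 | (1E,3S,4S)-1-bromo-2,4-dimethylhexa-1,5-dien-3-yl diisopinocampheylborinate | Br/C=C(\C)[C@@H](OB([C@@H]1C[C@@H]2C[C@H]([C@H]1C)C2(C)C)[C@@H]1C[C@@H]2C[C@H]([C@H]1C)C2(C)C)[C@@H](C)C=C | intermediate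
18 | (1E,3S,4S)-1-bromo-2,4-dimethylhexa-1,5-dien-3-ol | Br/C=C(\C)[C@@H](O)[C@@H](C)C=C | intermediate
19 | [(1E,3S,4S)-1-bromo-2,4-dimethylhexa-1,5-dien-3-yl]oxy(triethyl)silane | Br/C=C(\C)[C@@H](O[Si](CC)(CC)CC)[C@@H](C)C=C | intermediate
20 | (3S,4S,5E)-6-bromo-3,5-dimethyl-4-(triethylsilyloxy)hex-5-ene-1,2-diol (C2 epimers) | Br/C=C(\C)[C@@H](O[Si](CC)(CC)CC)[C@@H](C)C(O)CO | intermediate
21 | (2R,3S,4E)-5-bromo-2,4-dimethyl-3-(triethylsilyloxy)pent-4-enal | Br/C=C(\C)[C@@H](O[Si](CC)(CC)CC)[C@@H](C)C=O | intermediate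
22 | dilithium (Z)-2-ethylidene-3,5-dimethyl-6-[(2R,3R)-3-oxidopentan-2-yl]-2H-pyran-4-olate | [Li+].[Li+].CC1=C([O-])C(C)=C([C@H](C)[C@H]([O-])CC)O/C1=C\C | intermediate
23 | 2-[(2S,3S,4S,5S,6E)-7-bromo-3-hydroxy-4,6-dimethyl-5-(triethylsilyloxy)hept-6-en-2-yl]-6-[(2R,3R)-3-hydroxypentan-2-yl]-3,5-dimethyl-4H-pyran-4-one | Br/C=C(\C)[C@@H](O[Si](CC)(CC)CC)[C@@H](C)[C@H](O)[C@H](C)c1oc([C@H](C)[C@H](O)CC)c(C)c(=O)c1C | intermediate
24 | 2-[(2S,3S,4S,5S,6E)-7-bromo-3,5-dihydroxy-4,6-dimethylhept-6-en-2-yl]-6-[(2R,3R)-3-hydroxypentan-2-yl]-3,5-dimethyl-4H-pyran-4-one | Br/C=C(\C)[C@@H](O)[C@@H](C)[C@H](O)[C@H](C)c1oc([C@H](C)[C@H](O)CC)c(C)c(=O)c1C | intermediate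
25 | CNP0328559.2, name as in step 10 | CCc1oc([C@@H](C)/C=C(\C)[C@@H](O)[C@@H](C)[C@H](O)[C@H](C)c2oc([C@H](C)[C@H](O)CC)c(C)c(=O)c2C)c(C)c(=O)c1C | target

## Step count and risks
Total steps: 10. Longest linear sequence: 6 steps (1→2→3→4→9→10, or 5→6→7→8→9→10).

**Risk 1, step 10.**
- The trisubstituted bromide may insert slowly.
- The pyronylethyl radical may dimerise.
- The triol and two pyrones may bind nickel.
- The selectivity for a pyrone in place of an arene is untested.
- Fallback: form the same bond early on the small, fully protected bromide, and let the aldol be the last C–C bond. It sets out from 6 and 19. The nickel alkenylation applied to 19 gives the ring A diene silyl ether F1. OsO4/NaIO4/2,6-lutidine attacks the monosubstituted alkene, because the trisubstituted one is flanked by two branched carbons. This passes through the ring A vicinal diol F2 and gives the ring A aldehyde F3. Addition of 22 at −78 °C gives the 5-O-triethylsilyl ether of the target F4. The 1 M HCl quench brings the route back at 25.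

**Risk 2, step 9.**
- Felkin and 1,3-anti face control is reliable.
- The anti relation between the pyrone methine and the new carbinol rests on an open transition state and could be low or reversed.
- Fallback: set the methine by a second radical acyl coupling and the rest by a ketone aldol. It sets out from 9 and uses 12.
  - TESCl/imidazole gives the ring B silyl ether F5.
  - LiN(SiMe3)2 gives the silyl ether lithium dienolate F6.
  - C2Cl6 converts F6 into the ring B chloride F7; the epimer mixture at this carbon does not matter.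
  - Coupling with 7 as in step 3, but with (R,R)-Ph-BOX, gives the (R)-ethyl ketone F8.
  - c-Hex2BCl/Et3N enolises the ethyl side to the (E)-dicyclohexylboron enolate F9.
  - F9 adds to 12 in an anti aldol, anti to the resident methyl, and after hydrolytic work-up gives the β-hydroxy ketone F10.
  - Me4NBH(OAc)3 (Evans–Saksena hydroxyl-directed 1,3-anti reduction) gives the anti diol silyl ether F11.
  - 1 M HCl in THF brings the route back at 24.

**Risk 3, step 3.**
- The acyl coupling is untested on this chloride.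
- Ketone 8 carries a doubly activated methine that may racemise before reduction.
- Fallback: a polar aldol followed by enzymatic resolution, with no ketone stage. It sets out from 5, made from 4 as in step 2. Propanal at −78 °C gives, after removal of the syn isomer, the racemic anti aldol F12. Novozym 435 (immobilised Candida antarctica lipase B) with vinyl acetate acylates the (R)-carbinol to the (2R,3R)-acetate F13. This leaves the (2S,3S)-alcohol F14, which is separated. K2CO3/MeOH on F13 brings the route back at 9.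

## Further compounds
F1 | step 10 | ring A diene silyl ether, 2-ethyl-3,5-dimethyl-6-[(2S,3E,5S,6S)-4,6-dimethyl-5-(triethylsilyloxy)octa-3,7-dien-2-yl]-4H-pyran-4-one | CCc1oc([C@@H](C)/C=C(\C)[C@@H](O[Si](CC)(CC)CC)[C@@H](C)C=C)c(C)c(=O)c1C
F2 | step 10 | ring A vicinal diol (7,8-diol of F1, C7 epimers) | CCc1oc([C@@H](C)/C=C(\C)[C@@H](O[Si](CC)(CC)CC)[C@@H](C)C(O)CO)c(C)c(=O)c1C
F3 | step 10 | ring A aldehyde, (2R,3S,4E,6S)-6-(6-ethyl-3,5-dimethyl-4-oxo-4H-pyran-2-yl)-2,4-dimethyl-3-(triethylsilyloxy)hept-4-enal | CCc1oc([C@@H](C)/C=C(\C)[C@@H](O[Si](CC)(CC)CC)[C@@H](C)C=O)c(C)c(=O)c1C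
F4 | step 10 | 5-O-triethylsilyl ether of the target | CCc1oc([C@@H](C)/C=C(\C)[C@@H](O[Si](CC)(CC)CC)[C@@H](C)[C@H](O)[C@H](C)c2oc([C@H](C)[C@H](O)CC)c(C)c(=O)c2C)c(C)c(=O)c1C
F5 | step 9 | ring B silyl ether, 2-ethyl-3,5-dimethyl-6-[(2R,3R)-3-(triethylsilyloxy)pentan-2-yl]-4H-pyran-4-one | CCc1oc([C@H](C)[C@H](O[Si](CC)(CC)CC)CC)c(C)c(=O)c1C
F6 | step 9 | silyl ether lithium dienolate | [Li+].CC1=C([O-])C(C)=C([C@H](C)[C@H](O[Si](CC)(CC)CC)CC)O/C1=C\C
F7 | step 9 | ring B chloride, 2-(1-chloroethyl)-3,5-dimethyl-6-[(2R,3R)-3-(triethylsilyloxy)pentan-2-yl]-4H-pyran-4-one (C–Cl epimers) | CC(Cl)c1oc([C@H](C)[C@H](O[Si](CC)(CC)CC)CC)c(C)c(=O)c1C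
F8 | step 9 | (R)-ethyl ketone, 3,5-dimethyl-2-[(2R)-3-oxopentan-2-yl]-6-[(2R,3R)-3-(triethylsilyloxy)pentan-2-yl]-4H-pyran-4-one | CCC(=O)[C@H](C)c1oc([C@H](C)[C@H](O[Si](CC)(CC)CC)CC)c(C)c(=O)c1C
F9 | step 9 | (E)-dicyclohexylboron enolate of F8 | C/C=C(OB(C1CCCCC1)C1CCCCC1)\[C@H](C)c1oc([C@H](C)[C@H](O[Si](CC)(CC)CC)CC)c(C)c(=O)c1C
F10 | step 9 | β-hydroxy ketone (anti,anti aldol adduct) | Br/C=C(\C)[C@@H](O)[C@@H](C)C(=O)[C@H](C)c1oc([C@H](C)[C@H](O[Si](CC)(CC)CC)CC)c(C)c(=O)c1C
F11 | step 9 | anti diol silyl ether | Br/C=C(\C)[C@@H](O)[C@@H](C)[C@H](O)[C@H](C)c1oc([C@H](C)[C@H](O[Si](CC)(CC)CC)CC)c(C)c(=O)c1C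
F12 | step 3 | racemic anti aldol, (2R*,3R*)-isomer of 9 as the racemate | CCc1oc([C@H](C)[C@H](O)CC)c(C)c(=O)c1C.CCc1oc([C@@H](C)[C@@H](O)CC)c(C)c(=O)c1C
F13 | step 3 | (2R,3R)-acetate, (2R,3R)-2-(6-ethyl-3,5-dimethyl-4-oxo-4H-pyran-2-yl)pentan-3-yl acetate | CCc1oc([C@H](C)[C@H](OC(C)=O)CC)c(C)c(=O)c1C
F14 | step 3 | (2S,3S)-alcohol, enantiomer of 9 | CCc1oc([C@@H](C)[C@@H](O)CC)c(C)c(=O)c1C
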